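**Plan**

- Numbering: ring A is the 3,4,5-trimethoxyphenyl ring, C7 the benzylic carbon (OAc), C8 the methyl-bearing carbon (O-aryl), ring B the 2,6-dimethoxy-4-propenylphenyl ring (C1′ on O8, C4′ para to it).
- Retrosynthetic cuts, in order: the C4′–propenyl bond; the O8–C1′ aryl ether bond, with ring B traced back to a cyclohexane-1,3-dione carbenoid; the C7–OAc bond; both C–O bonds of a C7/C8 oxirane; the C7=C8 bond (Wittig).
- Forward: the chain is joined by a Z-selective Wittig reaction, the oxirane is closed by asymmetric oxygen transfer, acetic acid opens it at C7, the C8 hydroxyl captures a rhodium carbenoid, and ring B is then aromatised, methylated, borylated at C4′ and coupled with (E)-1-bromopropene.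
- Enabling feature: C7 and C8 carry vicinal oxygens in a threo relation on the 1-arylpropane chain and C7 is benzylic to ring A, so both oxygens can come from one epoxide of the Z C7=C8 alkene and be told apart by benzylic opening.
- Stereochemistry: C8 (R) is set by the chiral manganese salen catalyst and its C–O bond is never broken afterwards; C7 (R) arises from the (7S) epoxide carbon by inversion; the E alkene comes from the bromide with retention.

Key step: step 2

Assumption: the facial preference of the (S,S) catalyst is carried over from cis-β-methylstyrene and indene; if the methoxy groups were to reverse it, the (R,R) catalyst would be used and nothing else changes.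

**Route**

Step 1
Reactants: 1 3,4,5-trimethoxybenzaldehyde; 2 ethyltriphenylphosphonium bromide
Product: 4 (Z)-1,2,3-trimethoxy-5-(prop-1-enyl)benzene, via ethylidenetriphenylphosphorane 3 (not isolated)
Conditions: NaN(SiMe3)2, THF, −78 °C to 0 °C
Reagents that add atoms: none
Why: A lithium-free Wittig olefination of an aryl aldehyde with a non-stabilised ylide runs through the kinetically preferred cis-oxaphosphetane and should therefore give mainly the Z alkene, the minor E isomer being removed on AgNO3-impregnated silica before the epoxidation.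

Step 2
Reactants: 4 (Z)-1,2,3-trimethoxy-5-(prop-1-enyl)benzene
Product: 5 (2R,3S)-2-methyl-3-(3,4,5-trimethoxyphenyl)oxirane
Conditions: (S,S)-(salen)MnCl (5 mol %; salen = N,N′-bis(3,5-di-tert-butylsalicylidene)-1,2-cyclohexanediaminate), 4-phenylpyridine N-oxide (25 mol %), aq. NaOCl (pH 11.3, Na2HPO4 buffer), CH2Cl2, 0 °C
Reagents that add atoms: sodium hypochlorite, [Na+].[O-]Cl
Why: NaOCl oxidises the trivalent manganese salen chloride to a pentavalent manganese oxo species that the Z alkene approaches side-on; oxygen bonds first to C8 and the resulting C7 benzylic radical collapses onto the same oxygen. The closest known reaction is the Jacobsen–Katsuki epoxidation of cis-β-methylstyrene and indene, cis-disubstituted aryl alkenes being the best substrate class for this catalyst. The oxirane is the only ring formed and closes by a three-membered (3-exo) radical recombination at C7. C8 is fixed by the alkene face that the C2-symmetric diamine backbone and the tert-butyl groups leave open, and C7 follows because radical collapse should outrun C7–C8 rotation, so the cis relation is kept and the (7S,8R) epoxide results. The step needs enantiofacial control and retention of the cis geometry: the Z alkene, the only weakly radical-stabilising ring A, the low temperature and the axial N-oxide ligand should secure both, and any trans epoxide is removed by chromatography. Only the cis epoxide lets the later invertive attack at C7 end in the threo series.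

Step 3
Reactants: 5 (2R,3S)-2-methyl-3-(3,4,5-trimethoxyphenyl)oxirane
Product: 6 (1R,2R)-2-hydroxy-1-(3,4,5-trimethoxyphenyl)propyl acetate
Conditions: AcOH, KOAc (3 equiv), 40 °C
Reagents that add atoms: acetic acid, CC(=O)O
Why: Acidolysis of an aryl epoxide: hydrogen-bond activation by AcOH polarises the benzylic C7–O bond and acetate attacks C7 from the rear (borderline SN2 ring opening), so C7 is inverted from S to R while the C8–O bond and its R configuration are kept, which gives the threo (1R,2R) hydroxy acetate; the acetate buffer and the weakly cation-stabilising ring A (twisted 4-OMe, inductively withdrawing 3- and 5-OMe) should hold back free-cation opening, Meinwald rearrangement and acetyl migration to O8.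

Step 4
Reactants: 7 cyclohexane-1,3-dione
Product: 8 2-diazocyclohexane-1,3-dione
Conditions: 4-acetamidobenzenesulfonyl azide, Et3N, MeCN, 0 °C to 25 °C
Reagents that add atoms: 4-acetamidobenzenesulfonyl azide, CC(=O)Nc1ccc(cc1)S(=O)(=O)N=[N+]=[N-]
Why: Regitz diazo transfer: the enolate of the acidic 1,3-dione attacks the terminal nitrogen of the sulfonyl azide and loss of the sulfonamide leaves the stable acceptor/acceptor diazo compound.

Step 5
Reactants: 6 (1R,2R)-2-hydroxy-1-(3,4,5-trimethoxyphenyl)propyl acetate; 8 2-diazocyclohexane-1,3-dione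
Product: 9 (1R,2R)-2-[(2-hydroxy-6-oxocyclohex-1-en-1-yl)oxy]-1-(3,4,5-trimethoxyphenyl)propyl acetate
Conditions: Rh2(OAc)4 (2 mol %), PhCF3, 60 °C, 8 (2 equiv) added over 4 h
Reagents that add atoms: none
Why: Rhodium carbenoid O–H insertion: Rh2(OAc)4 turns 8 into an electrophilic diketo carbenoid that the C8 hydroxyl captures as an oxonium ylide followed by proton shift, so the new O8–C1′ bond forms at oxygen without touching the C8–O bond (R retained), under neutral conditions that leave the neighbouring acetate where it is, and slow addition of 8 keeps carbenoid dimerisation down.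

Step 6
Reactants: 9 (1R,2R)-2-[(2-hydroxy-6-oxocyclohex-1-en-1-yl)oxy]-1-(3,4,5-trimethoxyphenyl)propyl acetate
Product: 12 (1R,2R)-2-(2,6-dihydroxyphenoxy)-1-(3,4,5-trimethoxyphenyl)propyl acetate, via bis(trimethylsilyl) dienol ether 10 (not isolated), via bis(trimethylsilyl) resorcinol ether 11 (not isolated)
Conditions: TMSOTf (2.5 equiv), Et3N (3.5 equiv), CH2Cl2, 0 °C; solvent switch; DDQ (1.1 equiv), 2,4,6-collidine, PhH, 25 °C; then 1 M HCl, THF, 25 °C
Reagents that add atoms: none
Why: Dehydrogenative aromatisation of a silyl dienol ether (Saegusa-type oxidation done with a quinone): soft enolisation converts the enolised dione into a 1,3-bis(silyloxy)cyclohexa-1,3-diene from whose ring CH2 DDQ abstracts hydride to a triply oxygen-stabilised cation that loses a proton to the arene, and dilute acid then cleaves the two aryl silyl ethers without hydrolysing the acetate.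

Step 7
Reactants: 12 (1R,2R)-2-(2,6-dihydroxyphenoxy)-1-(3,4,5-trimethoxyphenyl)propyl acetate
Product: 13 (1R,2R)-2-(2,6-dimethoxyphenoxy)-1-(3,4,5-trimethoxyphenyl)propyl acetate
Conditions: MeI, K2CO3, acetone, 40 °C
Reagents that add atoms: iodomethane, CI
Why: Williamson O-methylation of the two phenols with anhydrous carbonate in acetone, conditions under which a secondary alkyl acetate is not cleaved and no free alcohol is present for acetyl migration.

Step 8
Reactants: 13 (1R,2R)-2-(2,6-dimethoxyphenoxy)-1-(3,4,5-trimethoxyphenyl)propyl acetate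
Product: 14 (1R,2R)-2-[2,6-dimethoxy-4-(4,4,5,5-tetramethyl-1,3,2-dioxaborolan-2-yl)phenoxy]-1-(3,4,5-trimethoxyphenyl)propyl acetate
Conditions: [Ir(OMe)(cod)]2 (2 mol %), 4,4′-di-tert-butyl-2,2′-bipyridine (4 mol %), B2pin2 (1.0 equiv), THF, 65 °C
Reagents that add atoms: bis(pinacolato)diboron, CC1(C)OB(OC1(C)C)B1OC(C)(C)C(C)(C)O1
Why: Iridium-catalysed aromatic C–H borylation is governed by sterics: H4′ of ring B is the only aryl hydrogen without an ortho substituent, whereas H2 and H6 of ring A are each flanked by a methoxy group and the side chain, so the boryl group should enter para to the ether oxygen, and the neutral conditions spare the acetate.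

Step 9
Reactants: 14 (1R,2R)-2-[2,6-dimethoxy-4-(4,4,5,5-tetramethyl-1,3,2-dioxaborolan-2-yl)phenoxy]-1-(3,4,5-trimethoxyphenyl)propyl acetate; 15 (E)-1-bromoprop-1-ene
Product: 16 (1R,2R)-2-{2,6-dimethoxy-4-[(E)-prop-1-enyl]phenoxy}-1-(3,4,5-trimethoxyphenyl)propyl acetate (Compound NP-024268)
Conditions: Pd(dppf)Cl2 (5 mol %), K3PO4 (2 equiv), THF/H2O (10:1), 50 °C, sealed tube
Reagents that add atoms: none
Why: Suzuki–Miyaura coupling of the aryl boronate with an alkenyl bromide proceeds with retention of the E geometry in oxidative addition to zerovalent palladium and in reductive elimination, and the mild phosphate base at 50 °C should leave the acetate intact.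

**Compound list**

1 | 3,4,5-trimethoxybenzaldehyde | COc1cc(C=O)cc(OC)c1OC | starting material
2 | ethyltriphenylphosphonium bromide | CC[P+](c1ccccc1)(c1ccccc1)c1ccccc1.[Br-] | starting material
3 | ethylidenetriphenylphosphorane | CC=P(c1ccccc1)(c1ccccc1)c1ccccc1 | intermediate
4 | (Z)-1,2,3-trimethoxy-5-(prop-1-enyl)benzene | C/C=C\c1cc(OC)c(OC)c(OC)c1 | intermediate
5 | (2R,3S)-2-methyl-3-(3,4,5-trimethoxyphenyl)oxirane | C[C@H]1O[C@H]1c1cc(OC)c(OC)c(OC)c1 | intermediate
6 | (1R,2R)-2-hydroxy-1-(3,4,5-trimethoxyphenyl)propyl acetate | O[C@H](C)[C@H](OC(C)=O)c1cc(OC)c(OC)c(OC)c1 | intermediate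
7 | cyclohexane-1,3-dione | O=C1CCCC(=O)C1 | starting material
8 | 2-diazocyclohexane-1,3-dione | [N-]=[N+]=C1C(=O)CCCC1=O | intermediate
9 | (1R,2R)-2-[(2-hydroxy-6-oxocyclohex-1-en-1-yl)oxy]-1-(3,4,5-trimethoxyphenyl)propyl acetate | O=C1CCCC(O)=C1O[C@H](C)[C@H](OC(C)=O)c1cc(OC)c(OC)c(OC)c1 | intermediate
10 | (1R,2R)-2-{[2,6-bis(trimethylsilyloxy)cyclohexa-1,5-dien-1-yl]oxy}-1-(3,4,5-trimethoxyphenyl)propyl acetate | C[Si](C)(C)OC1=CCCC(O[Si](C)(C)C)=C1O[C@H](C)[C@H](OC(C)=O)c1cc(OC)c(OC)c(OC)c1 | intermediate
11 | (1R,2R)-2-[2,6-bis(trimethylsilyloxy)phenoxy]-1-(3,4,5-trimethoxyphenyl)propyl acetate | C[Si](C)(C)Oc1cccc(O[Si](C)(C)C)c1O[C@H](C)[C@H](OC(C)=O)c1cc(OC)c(OC)c(OC)c1 | intermediate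
12 | (1R,2R)-2-(2,6-dihydroxyphenoxy)-1-(3,4,5-trimethoxyphenyl)propyl acetate | Oc1cccc(O)c1O[C@H](C)[C@H](OC(C)=O)c1cc(OC)c(OC)c(OC)c1 | intermediate
13 | (1R,2R)-2-(2,6-dimethoxyphenoxy)-1-(3,4,5-trimethoxyphenyl)propyl acetate | COc1cccc(OC)c1O[C@H](C)[C@H](OC(C)=O)c1cc(OC)c(OC)c(OC)c1 | intermediate
14 | (1R,2R)-2-[2,6-dimethoxy-4-(4,4,5,5-tetramethyl-1,3,2-dioxaborolan-2-yl)phenoxy]-1-(3,4,5-trimethoxyphenyl)propyl acetate | COc1cc(B2OC(C)(C)C(C)(C)O2)cc(OC)c1O[C@H](C)[C@H](OC(C)=O)c1cc(OC)c(OC)c(OC)c1 | intermediate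
15 | (E)-1-bromoprop-1-ene | C/C=C/Br | starting material
16 | (1R,2R)-2-{2,6-dimethoxy-4-[(E)-prop-1-enyl]phenoxy}-1-(3,4,5-trimethoxyphenyl)propyl acetate | C/C=C/c1cc(OC)c(O[C@H](C)[C@H](OC(C)=O)c2cc(OC)c(OC)c(OC)c2)c(OC)c1 | target

**Step count**

Total steps: 9. Longest linear sequence: 8 (steps 1–3 and 5–9); step 4 is a one-step side branch.

**Steps most likely to fail**

Step 6 (aromatisation of ring B). What may go wrong: ionisation of the benzylic C7–OAc bond by the silyl triflate, incomplete formation of the bis-silyl diene, or addition of the quinone to the electron-rich diene instead of clean hydride abstraction. The fallback sets out from 9 and comes back at 13. It masks one enol oxygen first as the methyl ether that the target needs and then aromatises an ordinary 3-alkoxycyclohexenone by an iodination/elimination cycle. Compound 9 would be O-methylated with (trimethylsilyl)diazomethane in MeOH/PhMe at 0 °C to the vinylogous ester (1R,2R)-2-[(2-methoxy-6-oxocyclohex-1-en-1-yl)oxy]-1-(3,4,5-trimethoxyphenyl)propyl acetate F1. Catalytic I2 in DMSO at 80 °C (iodination next to the ketone, loss of HI, reoxidation of HI by DMSO) should then give the phenol (1R,2R)-2-(2-hydroxy-6-methoxyphenoxy)-1-(3,4,5-trimethoxyphenyl)propyl acetate F2. One methylation with MeI and K2CO3 in acetone leads to 13.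

Step 3 (acetate opening of the epoxide). What may go wrong: partial opening through a free benzylic cation (erythro isomer and rearranged ketone), some attack at C8, and acetyl migration between O7 and O8. Attack at C8 followed by migration would give the enantiomer of 6 and so lower the optical purity. The fallback sets out from 5 and comes back at 13. It opens the epoxide with an oxygen nucleophile that cannot migrate and installs the acetate only after O8 has been arylated.

- Benzyl alcohol with catalytic BF3·OEt2 in CH2Cl2 at −30 °C should open 5 at C7 with inversion to (1R,2R)-1-(benzyloxy)-1-(3,4,5-trimethoxyphenyl)propan-2-ol F3.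
- The conditions of step 5 would give 2-{[(1R,2R)-1-(benzyloxy)-1-(3,4,5-trimethoxyphenyl)propan-2-yl]oxy}-3-hydroxycyclohex-2-en-1-one F4.
- The conditions of step 6 would pass through {[2-{[(1R,2R)-1-(benzyloxy)-1-(3,4,5-trimethoxyphenyl)propan-2-yl]oxy}cyclohexa-1,3-diene-1,3-diyl]bis(oxy)}bis(trimethylsilane) F5 and {[2-{[(1R,2R)-1-(benzyloxy)-1-(3,4,5-trimethoxyphenyl)propan-2-yl]oxy}-1,3-phenylene]bis(oxy)}bis(trimethylsilane) F6, neither isolated, to 2-{[(1R,2R)-1-(benzyloxy)-1-(3,4,5-trimethoxyphenyl)propan-2-yl]oxy}benzene-1,3-diol F7.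
- The conditions of step 7 would give 5-[(1R,2R)-1-(benzyloxy)-2-(2,6-dimethoxyphenoxy)propyl]-1,2,3-trimethoxybenzene F8.
- Hydrogenolysis (H2, Pd/C, EtOAc, 25 °C) would free (1R,2R)-2-(2,6-dimethoxyphenoxy)-1-(3,4,5-trimethoxyphenyl)propan-1-ol F9.
- Ac2O, pyridine and catalytic DMAP would convert F9 into 13.

Step 5 (carbenoid O–H insertion). What may go wrong: the diketo carbenoid is consumed by dimerisation, by attack on ring A or by the acetate carbonyl before the hindered secondary hydroxyl captures it. The fallback sets out from 6 and comes back at 13. It brings ring B in at the aromatic oxidation level as a quinone diazide, a less encumbered quinoid carbenoid precursor whose insertion product is already a phenol, so no dehydrogenation is needed. Commercially available 2-amino-3-methoxyphenol F10 would be diazotised (NaNO2, aq. HCl, 0 °C, then NaHCO3) to 6-diazo-5-methoxycyclohexa-2,4-dien-1-one F11. With Rh2(OAc)4 in CH2Cl2 at 25 °C, F11 should insert into the hydroxyl of 6 and give the phenol F2 described under step 6. Methylation with MeI and K2CO3 in acetone leads to 13.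

**Further compounds**

F1 | step 6 | (1R,2R)-2-[(2-methoxy-6-oxocyclohex-1-en-1-yl)oxy]-1-(3,4,5-trimethoxyphenyl)propyl acetate | COC1=C(O[C@H](C)[C@H](OC(C)=O)c2cc(OC)c(OC)c(OC)c2)C(=O)CCC1
F2 | step 6 | (1R,2R)-2-(2-hydroxy-6-methoxyphenoxy)-1-(3,4,5-trimethoxyphenyl)propyl acetate | COc1cccc(O)c1O[C@H](C)[C@H](OC(C)=O)c1cc(OC)c(OC)c(OC)c1
F3 | step 3 | (1R,2R)-1-(benzyloxy)-1-(3,4,5-trimethoxyphenyl)propan-2-ol | O[C@H](C)[C@H](OCc1ccccc1)c1cc(OC)c(OC)c(OC)c1
F4 | step 3 | 2-{[(1R,2R)-1-(benzyloxy)-1-(3,4,5-trimethoxyphenyl)propan-2-yl]oxy}-3-hydroxycyclohex-2-en-1-one | O=C1CCCC(O)=C1O[C@H](C)[C@H](OCc1ccccc1)c1cc(OC)c(OC)c(OC)c1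
F5 | step 3 | {[2-{[(1R,2R)-1-(benzyloxy)-1-(3,4,5-trimethoxyphenyl)propan-2-yl]oxy}cyclohexa-1,3-diene-1,3-diyl]bis(oxy)}bis(trimethylsilane) | C[Si](C)(C)OC1=CCCC(O[Si](C)(C)C)=C1O[C@H](C)[C@H](OCc1ccccc1)c1cc(OC)c(OC)c(OC)c1
F6 | step 3 | {[2-{[(1R,2R)-1-(benzyloxy)-1-(3,4,5-trimethoxyphenyl)propan-2-yl]oxy}-1,3-phenylene]bis(oxy)}bis(trimethylsilane) | C[Si](C)(C)Oc1cccc(O[Si](C)(C)C)c1O[C@H](C)[C@H](OCc1ccccc1)c1cc(OC)c(OC)c(OC)c1
F7 | step 3 | 2-{[(1R,2R)-1-(benzyloxy)-1-(3,4,5-trimethoxyphenyl)propan-2-yl]oxy}benzene-1,3-diol | Oc1cccc(O)c1O[C@H](C)[C@H](OCc1ccccc1)c1cc(OC)c(OC)c(OC)c1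
F8 | step 3 | 5-[(1R,2R)-1-(benzyloxy)-2-(2,6-dimethoxyphenoxy)propyl]-1,2,3-trimethoxybenzene | COc1cccc(OC)c1O[C@H](C)[C@H](OCc1ccccc1)c1cc(OC)c(OC)c(OC)c1
F9 | step 3 | (1R,2R)-2-(2,6-dimethoxyphenoxy)-1-(3,4,5-trimethoxyphenyl)propan-1-ol | COc1cccc(OC)c1O[C@H](C)[C@H](O)c1cc(OC)c(OC)c(OC)c1
F10 | step 5 | 2-amino-3-methoxyphenol | COc1cccc(O)c1N
F11 | step 5 | 6-diazo-5-methoxycyclohexa-2,4-dien-1-one | COC1=CC=CC(=O)C1=[N+]=[N-]
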